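**Retrosynthetic overview**
1. The target comes from trans-diaxial HBr addition to a 1-(chloromethyl)cyclohexene. That alkene comes from a Cl+-initiated C3–C8 cation–olefin closure of an acyclic (1E,3Z,6R)-trichlorotriene, a halogenated ocimene. Both events run in one flask as the last step.
2. The triene carries a single stereocentre (C6). C3, C4 and C7 are all set in that last flask.
3. The triene comes from a double OH→Cl exchange (inversion at C6) on a 2-methylidene-1,3-diol, which comes from isomerisation of the Sharpless epoxide of an E-allylic alcohol.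
4. The C10 chain is joined from an E-alkenylalane (propargyl alcohol + Me3Al) and a Z-enynyl bromide made from the commercial Z-enynol. The alkyne becomes the E-chlorovinyl group by hydrozirconation/NCS.
5. Ring order: the only ring, the cyclohexane, is formed last.

Assumption: 1 is bought as the pure Z isomer, and locants C1–C8 in the text are those of triene 11 (C1 = CHCl terminus, C8 = terminal CH2).

Step 1
Reactants: 1 (2Z)-3-methylpent-2-en-4-yn-1-ol
Product: 2 (3Z)-5-bromo-3-methylpent-3-en-1-yne
Conditions: PBr3 (0.4 equiv), Et2O, −10 °C, 1 h; used crude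
Reagents that add atoms: phosphorus tribromide, BrP(Br)Br
Why: PBr3 bromination of a primary allylic alcohol runs by SN2 displacement of its phosphite ester, which at low temperature keeps the Z alkene and leaves the alkyne alone; no stereocentre is formed.

Step 2
Reactants: 2 (3Z)-5-bromo-3-methylpent-3-en-1-yne; 3 prop-2-yn-1-ol
Product: 5 (2E,5Z)-2,6-dimethylocta-2,5-dien-7-yn-1-ol, via alkenylalane 4 (not isolated)
Conditions: 3, Me3Al (3 equiv), Cp2ZrCl2 (25 mol%), CH2Cl2, 0 °C to rt; strip excess Me3Al; THF; 2, Pd(PPh3)4 (5 mol%), 0 °C to rt; aq. potassium sodium tartrate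
Reagents that add atoms: trimethylaluminium, C[Al](C)C
Why: Negishi carboalumination adds Me and Al syn to give only the E-alkenylalane, and the zerovalent-palladium alkenyl–allyl coupling joins it to the CH2 end of the γ,γ-disubstituted allyl bromide with retention of both alkene geometries, while THF stops any carboalumination of the enyne C≡CH.

Step 3
Reactants: 5 (2E,5Z)-2,6-dimethylocta-2,5-dien-7-yn-1-ol
Product: 7 (2E,5Z,7E)-8-chloro-2,6-dimethylocta-2,5,7-trien-1-ol, via alkenylzirconocene 6 (not isolated)
Conditions: Cp2Zr(H)Cl (2.2 equiv), THF, 0 °C to rt; NCS (1.1 equiv), 0 °C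
Reagents that add atoms: N-chlorosuccinimide, O=C1CCC(=O)N1Cl
Why: Hydrozirconation is a syn, terminus-selective addition to the alkyne (the first equivalent only deprotonates the OH, and trisubstituted alkenes are inert), and NCS cleaves the C–Zr bond with retention to give the E-chlorovinyl group.

Step 4
Reactants: 7 (2E,5Z,7E)-8-chloro-2,6-dimethylocta-2,5,7-trien-1-ol
Product: 8 [(2S,3S)-3-[(2Z,4E)-5-chloro-3-methylpenta-2,4-dien-1-yl]-2-methyloxiran-2-yl]methanol
Conditions: Ti(OiPr)4 (10 mol%), L-(+)-diethyl tartrate (12 mol%), t-BuOOH (2 equiv), 4 Å MS, CH2Cl2, −20 °C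
Reagents that add atoms: tert-butyl hydroperoxide, CC(C)(C)OO
Why: Sharpless asymmetric epoxidation touches only the allylic-alcohol alkene, and L-(+)-tartrate delivers oxygen to the face that gives the (2S,3S)-epoxide (over 90% ee is usual for E-2-methylalk-2-en-1-ols), which fixes the future C6 centre.

Step 5
Reactants: 8 [(2S,3S)-3-[(2Z,4E)-5-chloro-3-methylpenta-2,4-dien-1-yl]-2-methyloxiran-2-yl]methanol
Product: 10 (3S,5Z,7E)-8-chloro-6-methyl-2-methylideneocta-5,7-diene-1,3-diol, via bis-TMS ether 9 (not isolated)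
Conditions: TMSOTf (2.5 equiv), DBU (3 equiv), toluene, −78 °C to rt; then K2CO3 (cat.), MeOH
Reagents that add atoms: none
Why: In the silyl-triflate-promoted epoxide-to-allylic-alcohol isomerisation, O-silylation weakens the tertiary C–O bond and DBU removes the least hindered proton (from CH3) to give the 1,1-disubstituted alkene, while the secondary C–O bond is never broken, so the carbinol stays S.

Step 6
Reactants: 10 (3S,5Z,7E)-8-chloro-6-methyl-2-methylideneocta-5,7-diene-1,3-diol
Product: 11 (1E,3Z,6R)-1,6-dichloro-7-(chloromethyl)-3-methylocta-1,3,7-triene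
Conditions: PPh3 (2.4 equiv), Cl3CC(O)CCl3 (2.6 equiv), CH2Cl2, −20 to 0 °C
Reagents that add atoms: hexachloroacetone, ClC(Cl)(Cl)C(=O)C(Cl)(Cl)Cl
Why: This Appel-type chlorination with PPh3/hexachloroacetone is the variant known for unrearranged allylic chlorides, so both alkoxyphosphonium salts are displaced by SN2 and the secondary one inverts cleanly (S alcohol to R chloride).

Step 7
Reactants: 11 (1E,3Z,6R)-1,6-dichloro-7-(chloromethyl)-3-methylocta-1,3,7-triene
Product: 13 (1R,2R,4S,5S)-1-bromo-2,4-dichloro-1-(chloromethyl)-5-[(E)-2-chloroethenyl]-5-methylcyclohexane, via chloromethylcyclohexene 12 (not isolated)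
Conditions: NCS (0.98 equiv), morpholine (10 mol%), (CF3)2CHOH, −10 °C, dark, until no N–Cl is left; then TMSBr (2 equiv), −10 to 10 °C
Reagents that add atoms: N-chlorosuccinimide, O=C1CCC(=O)N1Cl; bromotrimethylsilane, C[Si](C)(C)Br
Why: Proposed new method: the HFIP-activated N–Cl donor hands Cl+ to C4 of the chlorodiene (the only electron-rich π system, since the C7=C8 alkene is switched off by two allylic C–Cl bonds) to give the 4-chloro-1-chloroallyl cation, which in non-nucleophilic HFIP lives long enough for C8 to attack C3 through the chair that keeps the resident C6–Cl and the new C4–Cl bonds equatorial (C6 thereby chooses the diene face, and anti addition across the Z alkene, reinforced by the smaller axial demand of the flat chlorovinyl group, sets C3), the destabilised C7 cation then loses H-8 to give 12, and only when no N–Cl is left (it would oxidise bromide to Br+) is HBr released from TMSBr and HFIP, so that C8 is reprotonated and bromide enters C7 axially, anti to the new axial H (Markovnikov, trans-diaxial, and also the more stable epimer with CH2Cl equatorial); the closest known reaction types are N-halosuccinimide/HFIP haliranium-induced polyene cyclisation, cation cyclisations terminated by chloro-olefins and ionic HBr addition to 1-substituted cyclohexenes.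

**Compound list**
1 | (2Z)-3-methylpent-2-en-4-yn-1-ol | OC/C=C(/C)C#C | starting material
2 | (3Z)-5-bromo-3-methylpent-3-en-1-yne | BrC/C=C(/C)C#C | intermediate
3 | prop-2-yn-1-ol | OCC#C | starting material
4 | (E)-[3-(dimethylalumanyloxy)-2-methylprop-1-en-1-yl]dimethylalumane | C[Al](C)/C=C(\C)CO[Al](C)C | intermediate
5 | (2E,5Z)-2,6-dimethylocta-2,5-dien-7-yn-1-ol | OC/C(C)=C/C/C=C(/C)C#C | intermediate
6 | (1E)-alkenyl(chloro)zirconocene from 5, hydroxyl bound as chlorozirconocene alkoxide (cyclopentadienyl drawn σ-bound) | Cl[Zr](C1C=CC=C1)(C1C=CC=C1)OC/C(C)=C/C/C=C(/C)\C=C\[Zr](Cl)(C1C=CC=C1)C1C=CC=C1 | intermediate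
7 | (2E,5Z,7E)-8-chloro-2,6-dimethylocta-2,5,7-trien-1-ol | OC/C(C)=C/C/C=C(/C)\C=C\Cl | intermediate
8 | [(2S,3S)-3-[(2Z,4E)-5-chloro-3-methylpenta-2,4-dien-1-yl]-2-methyloxiran-2-yl]methanol | OC[C@]1(C)O[C@H]1C/C=C(/C)\C=C\Cl | intermediate
9 | bis(trimethylsilyl) ether of (3S,5Z,7E)-8-chloro-6-methyl-2-methylideneocta-5,7-diene-1,3-diol | C[Si](C)(C)OCC(=C)[C@@H](O[Si](C)(C)C)C/C=C(/C)\C=C\Cl | intermediate
10 | (3S,5Z,7E)-8-chloro-6-methyl-2-methylideneocta-5,7-diene-1,3-diol | OCC(=C)[C@@H](O)C/C=C(/C)\C=C\Cl | intermediate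
11 | (1E,3Z,6R)-1,6-dichloro-7-(chloromethyl)-3-methylocta-1,3,7-triene | ClCC(=C)[C@H](Cl)C/C=C(/C)\C=C\Cl | intermediate
12 | (3S,4S,6R)-4,6-dichloro-1-(chloromethyl)-3-[(E)-2-chloroethenyl]-3-methylcyclohex-1-ene | ClCC1=C[C@@](C)(/C=C/Cl)[C@@H](Cl)C[C@H]1Cl | intermediate
13 | (1R,2R,4S,5S)-1-bromo-2,4-dichloro-1-(chloromethyl)-5-[(E)-2-chloroethenyl]-5-methylcyclohexane | C[C@@]1(/C=C/Cl)C[C@@](Br)(CCl)[C@H](Cl)C[C@@H]1Cl | target

**Step count**
Total steps: 7. Longest linear sequence: 7 (1 to 13); 3 enters at step 2.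

**Steps most likely to fail**

Step 7 carries the most risk.
- Cl+ transfer and ring closure may not be coupled, in which case C4 forms on both diene faces.
- The hot C7 cation may be lost to solvent.
- HBr may add sluggishly, or may swap the allylic chlorides of 12 for bromide.

The fallback sets out from 11 and comes back at 13. It fixes C4 with a reagent and closes the ring with no oxidant present. Shi epoxidation (D-fructose-derived ketone, KHSO5 as 2KHSO5·KHSO4·K2SO4, K2CO3 buffer, MeCN/dimethoxymethane, 0 °C) attacks only the trisubstituted end of the chlorodiene. It gives (2S,3R)-2-[(E)-2-chloroethenyl]-3-[(2R)-2-chloro-3-(chloromethyl)but-3-en-1-yl]-2-methyloxirane F1. TMSOTf/DBU opens the tertiary allylic C–O bond with loss of a methyl proton to give [(1E,4R,6R)-1,6-dichloro-7-(chloromethyl)-3-methylideneocta-1,7-dien-4-yl]oxy(trimethyl)silane F2. Methanolysis gives (1E,4R,6R)-1,6-dichloro-7-(chloromethyl)-3-methylideneocta-1,7-dien-4-ol F3. PPh3/hexachloroacetone then inverts C4 to give (1E,4S,6R)-1,4,6-trichloro-7-(chloromethyl)-3-methylideneocta-1,7-diene F4. HBr (TMSBr in (CF3)2CHOH, −20 °C) protonates the methylidene CH2 of the diene and so gives the same 4-chloro-1-chloroallyl cation as in step 7. The C3–C8 bond closes through the same chair. Since nothing in the flask can oxidise bromide, bromide caps C7 directly to give 13.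

Step 6 is the second risk. SN2′ attack at the terminal CH2 would give the achiral isomer RCH=C(CH2Cl)2, and ion pairing would erode the ee at C6. The fallback sets out from 8 and comes back at 11. It makes the C6–Cl bond while that carbon is not yet allylic. PPh3/CCl4 (NaHCO3, reflux) turns 8 into (2R,3S)-2-(chloromethyl)-3-[(2Z,4E)-5-chloro-3-methylpenta-2,4-dien-1-yl]-2-methyloxirane F5. Li2CuCl4 in THF opens the epoxide at the secondary carbon with inversion, because the tertiary carbon is hindered and deactivated by CH2Cl. This gives (2S,3R,5Z,7E)-1,3,8-trichloro-2,6-dimethylocta-5,7-dien-2-ol F6. SOCl2/pyridine (0 °C) dehydrates the tertiary alcohol toward the methyl group to give 11.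

Step 2 is the third risk. Leftover Me3Al/Cp2ZrCl2 may carboaluminate the C≡CH of 2, and the π-allylpalladium intermediate may leak Z to E. The fallback sets out from 2 and comes back at 5. It couples a simple Grignard reagent and adds the oxygen afterwards. Me2C=CHMgBr (2.1 equiv, the first equivalent deprotonates the alkyne) with CuI (5 mol%) in THF at −30 °C displaces bromide by SN2 to give (3Z)-3,7-dimethylocta-3,6-dien-1-yne F7. SeO2 (cat.)/t-BuOOH in CH2Cl2, followed by NaBH4 to return any enal, hydroxylates the E-methyl group of the more electron-rich isopropylidene terminus to give 5.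

**Further compounds**
F1 | step 7 | (2S,3R)-2-[(E)-2-chloroethenyl]-3-[(2R)-2-chloro-3-(chloromethyl)but-3-en-1-yl]-2-methyloxirane | ClCC(=C)[C@H](Cl)C[C@H]1O[C@@]1(C)/C=C/Cl
F2 | step 7 | [(1E,4R,6R)-1,6-dichloro-7-(chloromethyl)-3-methylideneocta-1,7-dien-4-yl]oxy(trimethyl)silane | ClCC(=C)[C@H](Cl)C[C@@H](O[Si](C)(C)C)C(=C)/C=C/Cl
F3 | step 7 | (1E,4R,6R)-1,6-dichloro-7-(chloromethyl)-3-methylideneocta-1,7-dien-4-ol | ClCC(=C)[C@H](Cl)C[C@@H](O)C(=C)/C=C/Cl
F4 | step 7 | (1E,4S,6R)-1,4,6-trichloro-7-(chloromethyl)-3-methylideneocta-1,7-diene | ClCC(=C)[C@H](Cl)C[C@H](Cl)C(=C)/C=C/Cl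
F5 | step 6 | (2R,3S)-2-(chloromethyl)-3-[(2Z,4E)-5-chloro-3-methylpenta-2,4-dien-1-yl]-2-methyloxirane | ClC[C@]1(C)O[C@H]1C/C=C(/C)\C=C\Cl
F6 | step 6 | (2S,3R,5Z,7E)-1,3,8-trichloro-2,6-dimethylocta-5,7-dien-2-ol | ClC[C@](C)(O)[C@H](Cl)C/C=C(/C)\C=C\Cl
F7 | step 2 | (3Z)-3,7-dimethylocta-3,6-dien-1-yne | CC(C)=CC/C=C(/C)C#C
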